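The route cuts C3–C4 and C3=C10 back to a single carboxyl carbon. The feature exploited is acyclic C3, which bears three carbon groups: the oxygenated stereocentre C2, the exocyclic methylene C10 and the C4 methylene. It lies in no ring, and the benzoate ring is a spectator. Double addition of a (trimethylsilyl)methyl nucleophile to the ester of methyl (S)-glycerate acetonide, then loss of silanol, should give in one operation the 2-substituted allylsilane, with C2 intact and the allyl unit armed for union with prenal. The precursor is simply the acetonide-protected α,β-dihydroxy ester. Aryl ether formation at C1, peroxide displacement with inversion at C2 and late C5 oxidation complete the route.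

Key step: step 1

Assumption: the target is taken as the open-chain hydroperoxy enone drawn (not a cyclic peroxyhemiketal); atoms are numbered C1 (CH2OAr) to C7 along the chain, with C8 and C9 the methyls on C7 and C10 the methylene on C3; the C5 carbinol is carried as a mixture of epimers because that centre ends as the ketone.

Step 1
Reactants: 1 methyl (4S)-2,2-dimethyl-1,3-dioxolane-4-carboxylate; 2 (trimethylsilyl)methylmagnesium chloride
Product: 5 (4R)-2,2-dimethyl-4-[3-(trimethylsilyl)prop-1-en-2-yl]-1,3-dioxolane, via α-silyl ketone 3 (not isolated), via bis(silylmethyl) carbinol 4 (not isolated)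
Conditions: anhydrous CeCl3 (5 equiv), 2 (5 equiv), THF, −78 °C to rt; aq. NH4Cl; then silica gel, CH2Cl2, rt
Reagents that add atoms: none
Why: Transmetallation of 2 with CeCl3 gives a (trimethylsilyl)methylcerium reagent that adds to the ester carbonyl of 1; loss of methoxide gives ketone 3, a second addition gives the tertiary bis(β-silyl) alkoxide of 4, and on silica gel 4 undergoes acid-promoted Peterson elimination of trimethylsilanol from either of its two identical arms, so both directions deliver the same allylsilane 5. The closest known reaction type is the cerium-mediated double addition of a silylmethyl Grignard reagent to an ester followed by Peterson olefination, an established entry to 2-substituted allylsilanes. The former carboxyl carbon becomes C3 and the two new C–C bonds are those that end as C3–C4 and C3=C10; no ring is closed and no stereocentre is created. The selectivity required is complete double addition without enolisation of the very acidic α-silyl ketone 3 and without epimerisation of the α-alkoxy centre C2, and the weakly basic, strongly oxophilic organocerium secures both where the Grignard reagent alone would deprotonate. The dioxolane ring carries no acidic hydrogen, survives silica gel, and fixes the C1 and C2 oxygens in the arrangement that later becomes the (2R)-carbinol; the descriptor changes from S in 1 to R in 5 only because the alkenyl carbon ranks below the ring CH2O carbon.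

Step 2
Reactants: 5 (4R)-2,2-dimethyl-4-[3-(trimethylsilyl)prop-1-en-2-yl]-1,3-dioxolane; 6 3-methylbut-2-enal
Product: 7 2-[(4R)-2,2-dimethyl-1,3-dioxolan-4-yl]-6-methylhepta-1,5-dien-4-ol (both epimers at the carbinol carbon)
Conditions: BF3·OEt2 (1.1 equiv), CH2Cl2, −78 °C; aq. NaHCO3 at −78 °C
Reagents that add atoms: none
Why: Hosomi–Sakurai allylation: the BF3-activated aldehyde is attacked 1,2 (the β,β-dimethyl terminus disfavours conjugate addition) by the methylene terminus of the allylsilane, which becomes C4, and loss of the silyl group from the β-silyl cation turns the silylated carbon into the C10 methylene; the new C5 carbinol centre is left uncontrolled because it is oxidised in step 11.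

Step 3
Reactants: 7 2-[(4R)-2,2-dimethyl-1,3-dioxolan-4-yl]-6-methylhepta-1,5-dien-4-ol
Product: 8 tert-butyl({2-[(4R)-2,2-dimethyl-1,3-dioxolan-4-yl]-6-methylhepta-1,5-dien-4-yl}oxy)dimethylsilane (both epimers at the silyloxy carbon)
Conditions: TBSCl, imidazole, DMF, rt
Reagents that add atoms: tert-butyldimethylsilyl chloride, CC(C)(C)[Si](C)(C)Cl
Why: Silyl ether formation (imidazole-promoted silylation of a secondary alcohol) masks C5–OH so that the ketone, whose flanking C4 methylene would let the C3=C10 alkene slip into conjugation under base, is unveiled only after all basic steps.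

Step 4
Reactants: 8 tert-butyl({2-[(4R)-2,2-dimethyl-1,3-dioxolan-4-yl]-6-methylhepta-1,5-dien-4-yl}oxy)dimethylsilane
Product: 9 (2R)-5-[(tert-butyldimethylsilyl)oxy]-7-methyl-3-methylideneoct-6-ene-1,2-diol (both C5 epimers)
Conditions: pyridinium p-toluenesulfonate (cat.), MeOH, rt
Reagents that add atoms: none
Why: Acid-catalysed acetal exchange with methanol (acetonide cleavage) should remove the terminal isopropylidene group while the secondary TBS ether and both alkenes tolerate this weak pyridinium acid at room temperature; C2 is not involved and stays R.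

Step 5
Reactants: 9 (2R)-5-[(tert-butyldimethylsilyl)oxy]-7-methyl-3-methylideneoct-6-ene-1,2-diol
Product: 10 (2R)-5-[(tert-butyldimethylsilyl)oxy]-2-hydroxy-7-methyl-3-methylideneoct-6-en-1-yl 4-methylbenzenesulfonate
Conditions: TsCl (1.05 equiv), Et3N, Bu2SnO (cat.), CH2Cl2, 0 °C to rt
Reagents that add atoms: 4-methylbenzenesulfonyl chloride, Cc1ccc(cc1)S(Cl)(=O)=O
Why: Tin-catalysed regioselective sulfonylation of a 1,2-diol: the transient dibutylstannylene acetal activates the primary oxygen, so only C1–OH is tosylated and the secondary allylic C2–OH is kept for step 7.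

Step 6
Reactants: 10 (2R)-5-[(tert-butyldimethylsilyl)oxy]-2-hydroxy-7-methyl-3-methylideneoct-6-en-1-yl 4-methylbenzenesulfonate; 11 methyl 4-hydroxy-3-methoxybenzoate (methyl vanillate)
Product: 12 methyl 4-{[(2R)-5-[(tert-butyldimethylsilyl)oxy]-2-hydroxy-7-methyl-3-methylideneoct-6-en-1-yl]oxy}-3-methoxybenzoate
Conditions: K2CO3, DMF, 60 °C
Reagents that add atoms: none
Why: Williamson ether synthesis: the phenoxide of 11 displaces the primary tosylate in an SN2 reaction, and the vinyl epoxide that may form by internal displacement is opened by the same phenoxide at C1, so both paths should give 12 with C2 untouched.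

Step 7
Reactants: 12 methyl 4-{[(2R)-5-[(tert-butyldimethylsilyl)oxy]-2-hydroxy-7-methyl-3-methylideneoct-6-en-1-yl]oxy}-3-methoxybenzoate
Product: 13 methyl 4-{[(2R)-5-[(tert-butyldimethylsilyl)oxy]-2-(methanesulfonyloxy)-7-methyl-3-methylideneoct-6-en-1-yl]oxy}-3-methoxybenzoate
Conditions: Ms2O, Et3N, CH2Cl2, −20 °C; used at once
Reagents that add atoms: methanesulfonic anhydride, CS(=O)(=O)OS(C)(=O)=O
Why: Sulfonate ester formation at oxygen activates the C2 hydroxyl with retention, and the anhydride is used in place of the sulfonyl chloride so that no chloride ion is present to substitute the reactive allylic mesylate.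

Step 8
Reactants: 14 2,3-dimethylbut-2-ene
Product: 15 2-methoxypropan-2-yl hydroperoxide
Conditions: O3, MeOH/CH2Cl2, −78 °C; concentrated cold behind a shield and used as a solution
Reagents that add atoms: ozone, [O-][O+]=O; methanol, CO
Why: Ozonolysis in a participating solvent: cycloaddition and Criegee fragmentation of the symmetrical alkene give acetone and acetone carbonyl oxide, which methanol traps as the hydroperoxy ketal, a known preparation of this reagent.

Step 9
Reactants: 13 methyl 4-{[(2R)-5-[(tert-butyldimethylsilyl)oxy]-2-(methanesulfonyloxy)-7-methyl-3-methylideneoct-6-en-1-yl]oxy}-3-methoxybenzoate; 15 2-methoxypropan-2-yl hydroperoxide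
Product: 16 methyl 4-{[(2S)-5-[(tert-butyldimethylsilyl)oxy]-2-[(2-methoxypropan-2-yl)peroxy]-7-methyl-3-methylideneoct-6-en-1-yl]oxy}-3-methoxybenzoate
Conditions: 15 (2 equiv), CsOH·H2O (1.5 equiv), DMF, 0 °C to rt
Reagents that add atoms: none
Why: SN2 alkylation of a hydroperoxide: the cesium salt of 15, an α-effect nucleophile of low basicity, should displace the allylic mesylate in DMF with inversion, which turns the (2R)-sulfonate into the (2S)-peroxide of the target, while the ketal cap prevents a second alkylation and the peroxide anion is expelled again from any adduct with the aryl methyl ester.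

Step 10
Reactants: 16 methyl 4-{[(2S)-5-[(tert-butyldimethylsilyl)oxy]-2-[(2-methoxypropan-2-yl)peroxy]-7-methyl-3-methylideneoct-6-en-1-yl]oxy}-3-methoxybenzoate
Product: 17 methyl 4-{[(2S)-5-hydroxy-2-[(2-methoxypropan-2-yl)peroxy]-7-methyl-3-methylideneoct-6-en-1-yl]oxy}-3-methoxybenzoate
Conditions: Bu4NF/AcOH (1:1), THF, 0 °C to rt
Reagents that add atoms: none
Why: Fluoride-mediated desilylation driven by the Si–F bond, with acetic acid buffering the medium near neutrality so that neither base-induced Kornblum–DeLaMare fragmentation of the peroxide nor acid cleavage of the perketal sets in.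

Step 11
Reactants: 17 methyl 4-{[(2S)-5-hydroxy-2-[(2-methoxypropan-2-yl)peroxy]-7-methyl-3-methylideneoct-6-en-1-yl]oxy}-3-methoxybenzoate
Product: 18 methyl 4-{[(2S)-2-[(2-methoxypropan-2-yl)peroxy]-7-methyl-3-methylidene-5-oxooct-6-en-1-yl]oxy}-3-methoxybenzoate
Conditions: Dess–Martin periodinane, NaHCO3, CH2Cl2, 0 °C to rt
Reagents that add atoms: none
Why: Dess–Martin oxidation of the allylic secondary alcohol under buffered, non-basic conditions should give the enone, erase the stray C5 stereocentre and leave the C3=C10 alkene out of conjugation, with the capped peroxide inert to the iodane.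

Step 12
Reactants: 18 methyl 4-{[(2S)-2-[(2-methoxypropan-2-yl)peroxy]-7-methyl-3-methylidene-5-oxooct-6-en-1-yl]oxy}-3-methoxybenzoate
Product: 19 methyl 4-{[(2S)-2-hydroperoxy-7-methyl-3-methylidene-5-oxooct-6-en-1-yl]oxy}-3-methoxybenzoate (target)
Conditions: AcOH/THF/H2O (4:2:1), rt
Reagents that add atoms: none
Why: Mild acid hydrolysis of the mixed peroxy ketal should release the hydroperoxide together with acetone and methanol without breaking the O–O bond, touching C2 or isomerising the β,γ-unsaturated ketone.

Compound list
1 | methyl (4S)-2,2-dimethyl-1,3-dioxolane-4-carboxylate | COC(=O)[C@@H]1COC(C)(C)O1 | starting material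
2 | (trimethylsilyl)methylmagnesium chloride | C[Si](C)(C)C[Mg]Cl | starting material
3 | 1-[(4S)-2,2-dimethyl-1,3-dioxolan-4-yl]-2-(trimethylsilyl)ethan-1-one | C[Si](C)(C)CC(=O)[C@@H]1COC(C)(C)O1 | intermediate (not isolated)
4 | 2-[(4S)-2,2-dimethyl-1,3-dioxolan-4-yl]-1,3-bis(trimethylsilyl)propan-2-ol | C[Si](C)(C)CC(O)(C[Si](C)(C)C)[C@@H]1COC(C)(C)O1 | intermediate (not isolated)
5 | (4R)-2,2-dimethyl-4-[3-(trimethylsilyl)prop-1-en-2-yl]-1,3-dioxolane | C=C(C[Si](C)(C)C)[C@@H]1COC(C)(C)O1 | intermediate
6 | 3-methylbut-2-enal | CC(C)=CC=O | starting material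
7 | 2-[(4R)-2,2-dimethyl-1,3-dioxolan-4-yl]-6-methylhepta-1,5-dien-4-ol, carbinol epimers | C=C(CC(O)C=C(C)C)[C@@H]1COC(C)(C)O1 | intermediate
8 | tert-butyl({2-[(4R)-2,2-dimethyl-1,3-dioxolan-4-yl]-6-methylhepta-1,5-dien-4-yl}oxy)dimethylsilane, epimers at the silyloxy carbon | C=C(CC(O[Si](C)(C)C(C)(C)C)C=C(C)C)[C@@H]1COC(C)(C)O1 | intermediate
9 | (2R)-5-[(tert-butyldimethylsilyl)oxy]-7-methyl-3-methylideneoct-6-ene-1,2-diol, C5 epimers | C=C(CC(O[Si](C)(C)C(C)(C)C)C=C(C)C)[C@@H](O)CO | intermediate
10 | (2R)-5-[(tert-butyldimethylsilyl)oxy]-2-hydroxy-7-methyl-3-methylideneoct-6-en-1-yl 4-methylbenzenesulfonate, C5 epimers | C=C(CC(O[Si](C)(C)C(C)(C)C)C=C(C)C)[C@@H](O)COS(=O)(=O)c1ccc(C)cc1 | intermediate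
11 | methyl 4-hydroxy-3-methoxybenzoate (methyl vanillate) | COC(=O)c1ccc(O)c(OC)c1 | starting material
12 | methyl 4-{[(2R)-5-[(tert-butyldimethylsilyl)oxy]-2-hydroxy-7-methyl-3-methylideneoct-6-en-1-yl]oxy}-3-methoxybenzoate, C5 epimers | C=C(CC(O[Si](C)(C)C(C)(C)C)C=C(C)C)[C@@H](O)COc1ccc(C(=O)OC)cc1OC | intermediate
13 | methyl 4-{[(2R)-5-[(tert-butyldimethylsilyl)oxy]-2-(methanesulfonyloxy)-7-methyl-3-methylideneoct-6-en-1-yl]oxy}-3-methoxybenzoate, C5 epimers | C=C(CC(O[Si](C)(C)C(C)(C)C)C=C(C)C)[C@@H](OS(C)(=O)=O)COc1ccc(C(=O)OC)cc1OC | intermediate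
14 | 2,3-dimethylbut-2-ene | CC(C)=C(C)C | starting material
15 | 2-methoxypropan-2-yl hydroperoxide | COC(C)(C)OO | intermediate
16 | methyl 4-{[(2S)-5-[(tert-butyldimethylsilyl)oxy]-2-[(2-methoxypropan-2-yl)peroxy]-7-methyl-3-methylideneoct-6-en-1-yl]oxy}-3-methoxybenzoate, C5 epimers | C=C(CC(O[Si](C)(C)C(C)(C)C)C=C(C)C)[C@@H](COc1ccc(C(=O)OC)cc1OC)OOC(C)(C)OC | intermediate
17 | methyl 4-{[(2S)-5-hydroxy-2-[(2-methoxypropan-2-yl)peroxy]-7-methyl-3-methylideneoct-6-en-1-yl]oxy}-3-methoxybenzoate, C5 epimers | C=C(CC(O)C=C(C)C)[C@@H](COc1ccc(C(=O)OC)cc1OC)OOC(C)(C)OC | intermediate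
18 | methyl 4-{[(2S)-2-[(2-methoxypropan-2-yl)peroxy]-7-methyl-3-methylidene-5-oxooct-6-en-1-yl]oxy}-3-methoxybenzoate | C=C(CC(=O)C=C(C)C)[C@@H](COc1ccc(C(=O)OC)cc1OC)OOC(C)(C)OC | intermediate
19 | methyl 4-{[(2S)-2-hydroperoxy-7-methyl-3-methylidene-5-oxooct-6-en-1-yl]oxy}-3-methoxybenzoate | C=C(CC(=O)C=C(C)C)[C@@H](COc1ccc(C(=O)OC)cc1OC)OO | target

Total step count: 12. Longest linear sequence: 11 steps (steps 1–7 and 9–12); step 8 is a one-step branch that makes reagent 15.

Steps most likely to fail

Step 9 (peroxide displacement). The peroxide anion may attack the terminal methylene instead of C2 (SN2′) or act as a base (elimination towards the aryl enol ether, or fragmentation of the product peroxide), and any ionisation of the allylic sulfonate would erode the configuration at C2. The fallback sets out from mesylate 13 and comes back at perketal 16. The oxygen is delivered as hydrogen peroxide itself, a smaller and less basic nucleophile, by alkaline hydrogen peroxide displacement of the secondary mesylate (30% aq. H2O2 in large excess, KOH, MeOH, 0 °C). This is likewise an SN2 inversion and should give the free hydroperoxide methyl 4-{[(2S)-5-[(tert-butyldimethylsilyl)oxy]-2-hydroperoxy-7-methyl-3-methylideneoct-6-en-1-yl]oxy}-3-methoxybenzoate F1. The hydroperoxide is then capped with 2-methoxypropene and catalytic pyridinium p-toluenesulfonate in CH2Cl2 at 0 °C to give 16, so the order becomes substitution first and protection second, and reagent 15 is no longer needed.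

Step 2 (allylation of the enal). The Lewis acid may open the acetonide or ionise the dimethylallylic alkoxide as it forms, and conjugate addition may compete. The fallback sets out from allylsilane 5 and comes back at alcohol 7, replacing the cationic allylation by a neutral organometallic one. Bromodesilylation of 5 with N-bromosuccinimide (propylene oxide as acid scavenger, CH2Cl2, −78 °C) should give the allylic bromide (4R)-4-(3-bromoprop-1-en-2-yl)-2,2-dimethyl-1,3-dioxolane F2. A Barbier reaction of F2 with 3-methylbut-2-enal 6 and indium powder in THF/H2O at rt then gives 7 by clean 1,2-addition, with no Lewis acid present.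

Step 1 (double addition and elimination). The sequence may stall after the first addition through enolisation of ketone 3, the allylsilane may be protodesilylated during the elimination, or the C2 configuration may be eroded. The fallback sets out from ester 1 and comes back at allylsilane 5, building the same C3 substitution by cross-coupling. Ester 1 is converted into the Weinreb amide (4S)-N-methoxy-N,2,2-trimethyl-1,3-dioxolane-4-carboxamide F3 (MeNHOMe·HCl, iPrMgCl, THF, −20 °C). Addition of MeMgBr gives the methyl ketone 1-[(4S)-2,2-dimethyl-1,3-dioxolan-4-yl]ethan-1-one F4. Kinetic enolisation on the methyl side and trapping (KN(SiMe3)2, PhNTf2, THF, −78 °C) gives the enol triflate 1-[(4S)-2,2-dimethyl-1,3-dioxolan-4-yl]ethenyl trifluoromethanesulfonate F5. Kumada-type coupling of F5 with 2 under Pd(PPh3)4 catalysis in THF should then deliver 5.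

Further compounds
F1 | step 9 | methyl 4-{[(2S)-5-[(tert-butyldimethylsilyl)oxy]-2-hydroperoxy-7-methyl-3-methylideneoct-6-en-1-yl]oxy}-3-methoxybenzoate | C=C(CC(O[Si](C)(C)C(C)(C)C)C=C(C)C)[C@@H](COc1ccc(C(=O)OC)cc1OC)OO
F2 | step 2 | (4R)-4-(3-bromoprop-1-en-2-yl)-2,2-dimethyl-1,3-dioxolane | C=C(CBr)[C@@H]1COC(C)(C)O1
F3 | step 1 | (4S)-N-methoxy-N,2,2-trimethyl-1,3-dioxolane-4-carboxamide | CON(C)C(=O)[C@@H]1COC(C)(C)O1
F4 | step 1 | 1-[(4S)-2,2-dimethyl-1,3-dioxolan-4-yl]ethan-1-one | CC(=O)[C@@H]1COC(C)(C)O1
F5 | step 1 | 1-[(4S)-2,2-dimethyl-1,3-dioxolan-4-yl]ethenyl trifluoromethanesulfonate | C=C(OS(=O)(=O)C(F)(F)F)[C@@H]1COC(C)(C)O1
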